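Everything rests on the C13–C16 bond of ring D (C8–C14–C13–C16–C15). The key step exploits the tertiary carbinol C13 that stands next to the exocyclic C16=C17 methylene: this pair is the retron of a ketyl–alkyne cyclization, and its precursor, a C13 ketone, is also the handle that makes C12 oxidisable. Commercial gibberellic acid is therefore opened at ring D to an 8-propargyl 13-ketone that keeps rings A, B, C and the lactone; C12 is hydroxylated through the enolate, and SmI2 then closes ring D last, creating the C13–C16 bond, the C13 stereocentre and the 16-methylene in one operation. C12 is finally set by reduction of the 12-ketone.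

Key step: step 8

Assumption (chemistry): gibberellic acid, a bulk fermentation product, is taken as an admissible commercial starting material, so the route is a relay in which ring D is cleaved and built anew; gibberellane numbering is used, β is the face of ring C that carries the C9 hydrogen and the C15–C16 bridge, and C16 in 5 and 6 and C12 in 9 to 12 are carried as epimer mixtures because both centres are erased later.

Step 1
Reactants: 1 gibberellic acid
Product: 2 gibberellic acid 2-(trimethylsilyl)ethyl ester (C7 ester; 3β-OH and 13-OH free)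
Conditions: Me3SiCH2CH2OH (excess), EDC·HCl, DMAP (cat.), CH2Cl2, 0 °C to rt
Reagents that add atoms: 2-(trimethylsilyl)ethanol C[Si](C)(C)CCO
Why: Steglich esterification should take the carbodiimide-activated C7 acid onto the primary alcohol, used in excess, much faster than onto the secondary 3-OH or the tertiary 13-OH, under neutral conditions that spare the allylic lactone of ring A.

Step 2
Reactants: 2 gibberellic acid 2-(trimethylsilyl)ethyl ester
Product: 3 3-O-TBS-gibberellic acid 2-(trimethylsilyl)ethyl ester
Conditions: t-BuMe2SiCl, imidazole, DMF, rt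
Reagents that add atoms: tert-butyldimethylsilyl chloride CC(C)(C)[Si](C)(C)Cl
Why: Silyl ether formation with the chloride and imidazole should stop at the secondary allylic 3-OH because the tertiary bridgehead 13-OH is too hindered for this reagent.

Step 3
Reactants: 3 3-O-TBS-gibberellic acid 2-(trimethylsilyl)ethyl ester
Product: 5 17-nor-16-hydroxy derivative of 3 (13,16-diol; C16 epimers; C1=C2 kept), via 17-nor-16-ketone 4 (not isolated)
Conditions: O3, pyridine, CH2Cl2/MeOH, −78 °C; then NaBH4, −78 to 0 °C
Reagents that add atoms: ozone [O-][O+]=O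
Why: Ozonolysis with reductive work-up should cleave the electron-rich 1,1-disubstituted C16=C17 bond well before the C1=C2 bond, which two allylic C–O bonds deactivate, and NaBH4 then reduces the ozonolysis intermediates through ketone 4 to the diol, whose C16 configuration does not matter because the centre is destroyed in step 5.

Step 4
Reactants: 5 17-nor-13,16-diol (C16 epimers)
Product: 6 1,2-dihydro derivative of 5 (C16 epimers)
Conditions: H2 (1 atm), 5% Pd/BaSO4, EtOAc/pyridine, rt
Reagents that add atoms: none
Why: Heterogeneous catalytic hydrogenation should add hydrogen to the C1=C2 bond, the only olefin left, while pyridine poisoning of the catalyst holds back hydrogenolysis of the allylic C10–O bond of the lactone; no stereocentre is formed.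

Step 5
Reactants: 6 1,2-dihydro-17-nor-13,16-diol (C16 epimers)
Product: 7 13,16-seco keto aldehyde (C13 ketone in ring C; CH2–CHO = C15–C16 on C8)
Conditions: Pb(OAc)4, CH2Cl2, 0 °C
Reagents that add atoms: none
Why: Criegee glycol cleavage through a cyclic lead diester should break the C13–C16 bond of either C16 epimer and so open ring D to the C13 ketone and the C16 aldehyde without touching other groups.

Step 6
Reactants: 7 13,16-seco keto aldehyde
Product: 8 13,16-seco alkynyl ketone (C13 ketone; propargyl C15–C16≡C17H on C8)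
Conditions: dimethyl (1-diazo-2-oxopropyl)phosphonate, K2CO3, MeOH, 0 °C to rt
Reagents that add atoms: dimethyl (1-diazo-2-oxopropyl)phosphonate CC(=O)C(=[N+]=[N-])P(=O)(OC)OC
Why: The Ohira–Bestmann variant of the Seyferth–Gilbert homologation should turn the aldehyde into the terminal alkyne (the diazo carbon becomes C17), the hindered ring ketone being inert to the phosphonate anion and any reversible C12-to-C16 aldol being drained through the aldehyde.

Step 7
Reactants: 8 13,16-seco alkynyl ketone
Product: 10 12-triethylsilyloxy derivative of 8 (C12 epimers), via 12-hydroxy ketone potassium alkoxide 9 (not isolated)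
Conditions: KN(SiMe3)2 (1.05 equiv), THF, −78 °C; 2-(phenylsulfonyl)-3-phenyloxaziridine, −78 °C; then Et3SiCl, −78 to 0 °C
Reagents that add atoms: 2-(phenylsulfonyl)-3-phenyloxaziridine O=S(=O)(c1ccccc1)N1OC1c1ccccc1; chlorotriethylsilane CC[Si](Cl)(CC)CC
Why: Kinetic deprotonation should occur at C12 and not at C14, which is neopentyl and flanked by quaternary C8, and oxygen transfer from the oxaziridine to the enolate (Davis oxidation) followed by silylation of the alkoxide in the same flask should give the α-siloxy ketone; attack anti to ring B should favour the 12β epimer, but either epimer serves because C12 is reset in steps 10 and 11.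

Step 8
Reactants: 10 12-triethylsilyloxy 13,16-seco alkynyl ketone (C12 epimers)
Product: 11 3-O-TBS-12-O-TES-12-hydroxy-1,2-dihydrogibberellic acid 2-(trimethylsilyl)ethyl ester (ring D closed; 13-OH free; 16-methylene; C12 epimers)
Conditions: SmI2, HMPA, t-BuOH, THF, 0 °C to rt
Reagents that add atoms: none
Why: Single-electron transfer from SmI2 to the C13 ketone gives a samarium ketyl that adds to C16 of the propargyl arm on C8, and the resulting vinyl radical is reduced by a second SmI2 and protonated by t-BuOH to the exocyclic C16=C17 methylene; this is the established ketyl–alkyne reductive cyclization. Ring D (C8–C14–C13–C16–C15) closes in the 5-exo-dig mode through the C13–C16 bond, after ring C has flipped to the chair that holds the propargyl group axial. The only new stereocentre, C13, is controlled by C8: the arm sits on the β face and the bridged bicyclo[3.2.1]octane can form only with C16 on that face, which leaves the 13-hydroxyl equatorial as in the target. The step needs cyclization to outrun loss of the C12 siloxy group and plain reduction of the ketone; the alkyne hangs from quaternary C8 within bonding distance of the ketyl, a silyl ether is a poor leaving group, and in the 12β epimer the C12–O bond lies equatorial, near the nodal plane of the ketyl, in the reacting chair. Lactone, ester and silyl ethers are inert to SmI2 under these conditions, and both C12 epimers converge later.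

Step 9
Reactants: 11 ring-D-closed 12-O-TES compound (C12 epimers)
Product: 12 3-O-TBS-12-hydroxy-1,2-dihydrogibberellic acid 2-(trimethylsilyl)ethyl ester (12,13-diol; C12 epimers)
Conditions: PPTS (cat.), MeOH, rt
Reagents that add atoms: none
Why: Acid-catalysed methanolysis should remove the triethylsilyl ether (also from the 13-oxygen, should it have migrated there in step 8) much faster than the hindered secondary TBS ether, and the buffered acid is too weak to protonate the 16-ene.

Step 10
Reactants: 12 12,13-diol (C12 epimers)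
Product: 13 3-O-TBS-12-oxo-1,2-dihydrogibberellic acid 2-(trimethylsilyl)ethyl ester (13-hydroxy 12-ketone)
Conditions: SO3·pyridine, DMSO, Et3N, CH2Cl2, 0 °C
Reagents that add atoms: none
Why: Parikh–Doering oxidation with activated DMSO should convert the secondary 12-OH of either epimer into the ketone, leave the tertiary 13-OH alone and, unlike periodinane or periodate oxidants, cannot cleave the 1,2-diol.

Step 11
Reactants: 13 13-hydroxy 12-ketone
Product: 14 3-O-TBS-12α-hydroxy-1,2-dihydrogibberellic acid 2-(trimethylsilyl)ethyl ester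
Conditions: NaBH4, MeOH/THF, −40 °C
Reagents that add atoms: none
Why: Hydride reduction of the ketone in the rigid bicyclo[3.2.1]octane should come from the β face, because the α face of C12 is closed by C10, which stands axial on ring C and syn to the axial trajectory, so that the 12-hydroxyl ends up α and axial as in the target (substrate control).

Step 12
Reactants: 14 3-O-TBS-12α-hydroxy-1,2-dihydrogibberellic acid 2-(trimethylsilyl)ethyl ester
Product: 15 12α-hydroxy-1,2-dihydrogibberellic acid (target)
Conditions: Bu4NF, AcOH, THF, rt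
Reagents that add atoms: none
Why: Fluoride should cleave the TBS ether by attack at silicon and the 2-(trimethylsilyl)ethyl ester by β-elimination of ethene in one operation, the acetic acid buffer preventing retro-aldol epimerisation at C3 of the freed β-hydroxy lactone.

Compound list

1 | gibberellic acid (3β,13-dihydroxy-20-norgibberella-1,16-diene-7,19-dioic acid 19,10-lactone) | C=C1C[C@]23C[C@@]1(O)CC[C@H]2[C@@]12C=C[C@H](O)[C@@](C)(C(=O)O1)[C@H]2[C@@H]3C(=O)O | starting material
2 | gibberellic acid 2-(trimethylsilyl)ethyl ester | C=C1C[C@]23C[C@@]1(O)CC[C@H]2[C@@]12C=C[C@H](O)[C@@](C)(C(=O)O1)[C@H]2[C@@H]3C(=O)OCC[Si](C)(C)C | intermediate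
3 | 3-O-TBS-gibberellic acid 2-(trimethylsilyl)ethyl ester | C=C1C[C@]23C[C@@]1(O)CC[C@H]2[C@@]12C=C[C@H](O[Si](C)(C)C(C)(C)C)[C@@](C)(C(=O)O1)[C@H]2[C@@H]3C(=O)OCC[Si](C)(C)C | intermediate
4 | 17-nor-16-oxo derivative of 3 (13-hydroxy 16-ketone; not isolated) | O=C1C[C@]23C[C@@]1(O)CC[C@H]2[C@@]12C=C[C@H](O[Si](C)(C)C(C)(C)C)[C@@](C)(C(=O)O1)[C@H]2[C@@H]3C(=O)OCC[Si](C)(C)C | intermediate
5 | 17-nor-16-hydroxy derivative of 3 (13,16-diol; C16 epimers; C1=C2 kept) | OC1C[C@]23C[C@@]1(O)CC[C@H]2[C@@]12C=C[C@H](O[Si](C)(C)C(C)(C)C)[C@@](C)(C(=O)O1)[C@H]2[C@@H]3C(=O)OCC[Si](C)(C)C | intermediate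
6 | 1,2-dihydro derivative of 5 (C16 epimers) | OC1C[C@]23C[C@@]1(O)CC[C@H]2[C@@]12CC[C@H](O[Si](C)(C)C(C)(C)C)[C@@](C)(C(=O)O1)[C@H]2[C@@H]3C(=O)OCC[Si](C)(C)C | intermediate
7 | 13,16-seco keto aldehyde (C13 ketone; CH2CHO on C8; 3-O-TBS; 2-(trimethylsilyl)ethyl ester) | O=CC[C@]23CC(=O)CC[C@H]2[C@@]12CC[C@H](O[Si](C)(C)C(C)(C)C)[C@@](C)(C(=O)O1)[C@H]2[C@@H]3C(=O)OCC[Si](C)(C)C | intermediate
8 | 13,16-seco alkynyl ketone (C13 ketone; propargyl on C8) | C#CC[C@]23CC(=O)CC[C@H]2[C@@]12CC[C@H](O[Si](C)(C)C(C)(C)C)[C@@](C)(C(=O)O1)[C@H]2[C@@H]3C(=O)OCC[Si](C)(C)C | intermediate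
9 | 12-hydroxy derivative of 8 (C12 epimers; formed as the potassium alkoxide; not isolated) | C#CC[C@]23CC(=O)C(O)C[C@H]2[C@@]12CC[C@H](O[Si](C)(C)C(C)(C)C)[C@@](C)(C(=O)O1)[C@H]2[C@@H]3C(=O)OCC[Si](C)(C)C | intermediate
10 | 12-triethylsilyloxy derivative of 8 (C12 epimers) | C#CC[C@]23CC(=O)C(O[Si](CC)(CC)CC)C[C@H]2[C@@]12CC[C@H](O[Si](C)(C)C(C)(C)C)[C@@](C)(C(=O)O1)[C@H]2[C@@H]3C(=O)OCC[Si](C)(C)C | intermediate
11 | 3-O-TBS-12-O-TES-12-hydroxy-1,2-dihydrogibberellic acid 2-(trimethylsilyl)ethyl ester (ring D closed; C12 epimers) | C=C1C[C@]23C[C@@]1(O)C(O[Si](CC)(CC)CC)C[C@H]2[C@@]12CC[C@H](O[Si](C)(C)C(C)(C)C)[C@@](C)(C(=O)O1)[C@H]2[C@@H]3C(=O)OCC[Si](C)(C)C | intermediate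
12 | 3-O-TBS-12-hydroxy-1,2-dihydrogibberellic acid 2-(trimethylsilyl)ethyl ester (C12 epimers) | C=C1C[C@]23C[C@@]1(O)C(O)C[C@H]2[C@@]12CC[C@H](O[Si](C)(C)C(C)(C)C)[C@@](C)(C(=O)O1)[C@H]2[C@@H]3C(=O)OCC[Si](C)(C)C | intermediate
13 | 3-O-TBS-12-oxo-1,2-dihydrogibberellic acid 2-(trimethylsilyl)ethyl ester | C=C1C[C@]23C[C@@]1(O)C(=O)C[C@H]2[C@@]12CC[C@H](O[Si](C)(C)C(C)(C)C)[C@@](C)(C(=O)O1)[C@H]2[C@@H]3C(=O)OCC[Si](C)(C)C | intermediate
14 | 3-O-TBS-12α-hydroxy-1,2-dihydrogibberellic acid 2-(trimethylsilyl)ethyl ester | C=C1C[C@]23C[C@@]1(O)[C@@H](O)C[C@H]2[C@@]12CC[C@H](O[Si](C)(C)C(C)(C)C)[C@@](C)(C(=O)O1)[C@H]2[C@@H]3C(=O)OCC[Si](C)(C)C | intermediate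
15 | 12α-hydroxy-1,2-dihydrogibberellic acid (3β,12α,13-trihydroxy-20-norgibberell-16-ene-7,19-dioic acid 19,10-lactone; CNP0260503.1) | C=C1C[C@]23C[C@@]1(O)[C@@H](O)C[C@H]2[C@@]12CC[C@H](O)[C@@](C)(C(=O)O1)[C@H]2[C@@H]3C(=O)O | target

Total step count: 12. Longest linear sequence: 12 steps (1 to 15).

Steps most likely to fail

Step 8. The ketyl may take up a second electron and expel the C12 siloxy group, or be reduced to the alcohol before it reaches the alkyne. The fallback closes the same bond by a polar addition that involves no ketyl. It sets out from 10: Markovnikov hydrobromination of the alkyne (B-bromo-9-borabicyclo[3.3.1]nonane, CH2Cl2, 0 °C; then AcOH) should give the 2-bromoallyl ketone F1. A Nozaki–Hiyama–Kishi reaction (CrCl2, NiCl2 cat., DMF, rt) should then add the vinylchromium species to the C13 ketone and return to the route at 11.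

Step 7. Deprotonation may be shared between C12, C14 and the alkyne C–H, and the potassium alkoxide may isomerise the α-ketol before it is silylated. The fallback replaces enolate chemistry by enamine catalysis and sets out from 8. Proline-catalysed α-aminoxylation with nitrosobenzene (DMSO, rt) should give the 12-anilinooxy ketone F2, since the enamine can form only toward C12; toward C14 it would clash with quaternary C8. N–O cleavage (CuSO4 cat., MeOH, 0 °C) gives 9, here isolated, and Et3SiCl/imidazole in DMF gives 10, where the route is rejoined.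

Step 11. Hydride delivery may lose its facial preference if the β face, which carries bridge carbon C16, proves as hindered as the α face, so that both 12-epimers form. The fallback fixes C12 before the ring closure under thermodynamic control and sets out from 10. Equilibration with DBU (toluene, rt) should enrich the 12α-siloxy ketone F3, whose siloxy group is equatorial on the preferred chair of the seco ketone. Cyclization with SmI2 as in step 8 gives the 12α-siloxy tetracycle F4, and PPTS/MeOH then gives 14 directly, where the route is rejoined; 12 and 13 are bypassed.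

Further compounds
F1 | step 8 | 2-bromoallyl ketone (C8–CH2–C(Br)=CH2; 13-oxo; 12-OTES, C12 epimers; 3-O-TBS; 2-(trimethylsilyl)ethyl ester) | C=C(Br)C[C@]23CC(=O)C(O[Si](CC)(CC)CC)C[C@H]2[C@@]12CC[C@H](O[Si](C)(C)C(C)(C)C)[C@@](C)(C(=O)O1)[C@H]2[C@@H]3C(=O)OCC[Si](C)(C)C
F2 | step 7 | 12-anilinooxy derivative of 8 (C12 configuration inconsequential) | C#CC[C@]23CC(=O)C(ONc4ccccc4)C[C@H]2[C@@]12CC[C@H](O[Si](C)(C)C(C)(C)C)[C@@](C)(C(=O)O1)[C@H]2[C@@H]3C(=O)OCC[Si](C)(C)C
F3 | step 11 | 12α epimer of 10 (12α-triethylsilyloxy 13,16-seco alkynyl ketone) | C#CC[C@]23CC(=O)[C@@H](O[Si](CC)(CC)CC)C[C@H]2[C@@]12CC[C@H](O[Si](C)(C)C(C)(C)C)[C@@](C)(C(=O)O1)[C@H]2[C@@H]3C(=O)OCC[Si](C)(C)C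
F4 | step 11 | 12α epimer of 11 (3-O-TBS-12α-O-TES-12-hydroxy-1,2-dihydrogibberellic acid 2-(trimethylsilyl)ethyl ester) | C=C1C[C@]23C[C@@]1(O)[C@@H](O[Si](CC)(CC)CC)C[C@H]2[C@@]12CC[C@H](O[Si](C)(C)C(C)(C)C)[C@@](C)(C(=O)O1)[C@H]2[C@@H]3C(=O)OCC[Si](C)(C)C
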